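**Plan**

- Retrosynthesis: the four O–benzyl bonds and the lactol C–O go first. The 4‑aryl chroman is then cut at C3–C4 and O1–C2 (quinone methide + enamine) and at the C5'–C4 aryl–carbinol bond. The remaining isoflavan regains a CH2OH on C3 and is cut at O1–C2 to an oxetane, which leads back to a diol, a benzylated arylmalonate and an aryl bromide.
- Enabling feature: in the chroman that carries the central ring, C3 lies between the O1‑bound C2H2 and the benzylic C4H2. With one extra CH2OH on C3, C2 and that arm are the two CH2 groups of a 3‑aryl‑3‑(2‑hydroxybenzyl)oxetane whose ring‑A phenol becomes O1.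
- Forward order: arylmalonate → benzylation with ring A → diol → oxetane → first chroman → loss of the arm as CO → aryllithium addition to the second ring‑A aldehyde → second chroman by [4+2] → lactol reduction → hydrogenolysis.
- Stereochemistry: C3 of the first chroman is set by a chiral phosphoric acid and kept in the decarbonylation (retention). C3 and C4 of the second chroman are set by an (R)‑diphenylprolinol silyl ether; the 3,4‑trans arrangement is also the thermodynamic one.

Key step: step 11

Assumption: the sense of induction of both chiral catalysts is assigned by analogy with related reactions; if either proves reversed, the antipodal catalyst is used and nothing else changes.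

**Route**

Step 1
Reactants: 1 2-bromo-5-methoxyphenol
Product: 2 2-(benzyloxy)-1-bromo-4-methoxybenzene
Conditions: BnBr, K2CO3, DMF, rt
Reagents that add atoms: benzyl bromide, BrCc1ccccc1
Why: Williamson etherification of the phenoxide with a benzylic bromide is fast and clean, and the benzyl ether lasts until the final hydrogenolysis.

Step 2
Reactants: 2 2-(benzyloxy)-1-bromo-4-methoxybenzene; 3 diethyl malonate
Product: 4 diethyl 2-[2-(benzyloxy)-4-methoxyphenyl]malonate
Conditions: Pd(dba)2 (2 mol%), P(t-Bu)3·HBF4 (4 mol%), K3PO4, PhMe, 80 °C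
Reagents that add atoms: none
Why: Palladium-catalysed α-arylation of a malonate (Buchwald–Hartwig-type enolate coupling), in which the bulky electron-rich phosphine drives oxidative addition into the electron-rich ortho-alkoxy bromide and the product, held as its potassium enolate, cannot be arylated twice.

Step 3
Reactants: 4 diethyl 2-[2-(benzyloxy)-4-methoxyphenyl]malonate
Product: 5 diethyl 2-[2-(benzyloxy)-5-bromo-4-methoxyphenyl]malonate
Conditions: NBS (1.0 equiv), MeCN, 0 °C
Reagents that add atoms: N-bromosuccinimide, O=C1CCC(=O)N1Br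
Why: Electrophilic aromatic bromination should go para to OBn and ortho to OMe, the only ring carbon activated by both oxygens and not flanked by two substituents, which is the carbon that becomes C5' of the central ring.

Step 4
Reactants: 6 4-(benzyloxy)-2-hydroxybenzaldehyde
Product: 7 2-(allyloxy)-4-(benzyloxy)benzaldehyde
Conditions: allyl bromide, K2CO3, DMF, rt
Reagents that add atoms: allyl bromide, C=CCBr
Why: Williamson etherification; the allyl ether is orthogonal to the benzyl ethers, the aryl bromide and the later oxetane, so this oxygen alone can be unmasked before the key step.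

Step 5
Reactants: 7 2-(allyloxy)-4-(benzyloxy)benzaldehyde
Product: 8 [2-(allyloxy)-4-(benzyloxy)phenyl]methanol
Conditions: NaBH4, MeOH/THF, 0 °C
Reagents that add atoms: none
Why: Borohydride reduction of an aryl aldehyde to the benzylic alcohol leaves both ethers untouched.

Step 6
Reactants: 8 [2-(allyloxy)-4-(benzyloxy)phenyl]methanol
Product: 9 2-(allyloxy)-4-(benzyloxy)-1-(bromomethyl)benzene
Conditions: PBr3, pyridine (cat.), Et2O, 0 °C; used crude
Reagents that add atoms: phosphorus tribromide, BrP(Br)Br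
Why: Bromination of a benzylic alcohol through its phosphite ester (substitution by bromide); the electron-rich benzylic bromide is kept cold and used at once to avoid self-alkylation.

Step 7
Reactants: 5 diethyl 2-[2-(benzyloxy)-5-bromo-4-methoxyphenyl]malonate; 9 2-(allyloxy)-4-(benzyloxy)-1-(bromomethyl)benzene
Product: 10 diethyl 2-[2-(allyloxy)-4-(benzyloxy)benzyl]-2-[2-(benzyloxy)-5-bromo-4-methoxyphenyl]malonate
Conditions: NaH, THF/DMF, 0 °C → rt
Reagents that add atoms: none
Why: Malonate alkylation (SN2) of the tertiary carbanion with a reactive benzylic bromide creates the quaternary carbon that carries both the aryl and the benzyl group.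

Step 8
Reactants: 10 diethyl 2-[2-(allyloxy)-4-(benzyloxy)benzyl]-2-[2-(benzyloxy)-5-bromo-4-methoxyphenyl]malonate
Product: 11 2-[2-(allyloxy)-4-(benzyloxy)benzyl]-2-[2-(benzyloxy)-5-bromo-4-methoxyphenyl]propane-1,3-diol
Conditions: LiAlH4, THF, 0 °C → rt; Rochelle salt work-up
Reagents that add atoms: none
Why: Hydride reduction of both esters gives the prochiral 2,2-disubstituted propane-1,3-diol, the aryl bromide and the allyl and benzyl ethers being inert to LiAlH4 at or below room temperature.

Step 9
Reactants: 11 2-[2-(allyloxy)-4-(benzyloxy)benzyl]-2-[2-(benzyloxy)-5-bromo-4-methoxyphenyl]propane-1,3-diol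
Product: 13 3-[2-(allyloxy)-4-(benzyloxy)benzyl]-3-[2-(benzyloxy)-5-bromo-4-methoxyphenyl]oxetane, via monotosylate 12 (not isolated)
Conditions: KOt-Bu (1.05 equiv), TsCl (1.0 equiv), THF, 0 °C; then KOt-Bu (1.2 equiv), 0 → 50 °C
Reagents that add atoms: none
Why: Monosulfonylation of the symmetric diol followed by intramolecular Williamson etherification (4-exo-tet) is helped by the gem-disubstituent effect, the basic non-ionising medium suppresses aryl-assisted solvolysis of the neophyl-type tosylate, and an alkoxide base instead of an alkyllithium spares the C–Br bond.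

Step 10
Reactants: 13 3-[2-(allyloxy)-4-(benzyloxy)benzyl]-3-[2-(benzyloxy)-5-bromo-4-methoxyphenyl]oxetane
Product: 14 5-(benzyloxy)-2-({3-[2-(benzyloxy)-5-bromo-4-methoxyphenyl]oxetan-3-yl}methyl)phenol
Conditions: Pd(PPh3)4 (5 mol%), morpholine, THF, rt
Reagents that add atoms: none
Why: Tsuji–Trost deallylation, in which Pd(0) ionises the allyl aryl ether and morpholine traps the π-allyl complex, under conditions where the oxetane, the benzyl ethers and (at room temperature) the aryl bromide should not react.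

Step 11
Reactants: 14 5-(benzyloxy)-2-({3-[2-(benzyloxy)-5-bromo-4-methoxyphenyl]oxetan-3-yl}methyl)phenol
Product: 15 [(3R)-7-(benzyloxy)-3-[2-(benzyloxy)-5-bromo-4-methoxyphenyl]chroman-3-yl]methanol
Conditions: (R)-STRIP (SPINOL phosphoric acid with 2,4,6-i-Pr3C6H2 groups, 10 mol%), PhMe (0.05 M), 25–40 °C
Reagents that add atoms: none
Why: The phosphoric acid acts bifunctionally, its P–OH hydrogen-bonding to the oxetane oxygen while its P=O accepts the phenolic O–H, so the phenol oxygen attacks one of the two enantiotopic oxetane CH2 carbons in an SN2 displacement that releases about 25 kcal/mol of ring strain and forms O1–C2. The closest known reaction type is the chiral phosphoric acid-catalysed intramolecular desymmetrisation of 3,3-disubstituted oxetanes by tethered oxygen nucleophiles. The chroman closes in a 6-exo-tet mode, the breaking C–O bond lying outside the new ring and the oxetane oxygen remaining as the CH2OH arm. The quaternary C3 becomes stereogenic through the catalyst alone, whose flanking aryl groups make the two CH2 groups diastereotopic in the hydrogen-bonded complex by forcing the bulky ortho-benzyloxy aryl group away from the catalyst wall. The step needs the catalysed opening to outrun any uncatalysed or aryl-assisted opening; this is secured because the electrophilic carbons are primary (no SN1 path), the single free phenol is the only nucleophile the catalyst can activate, and the apolar solvent keeps the reaction inside the hydrogen-bonded complex.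

Step 12
Reactants: 15 [(3R)-7-(benzyloxy)-3-[2-(benzyloxy)-5-bromo-4-methoxyphenyl]chroman-3-yl]methanol
Product: 16 (3S)-7-(benzyloxy)-3-[2-(benzyloxy)-5-bromo-4-methoxyphenyl]chroman-3-carbaldehyde
Conditions: Dess–Martin periodinane, NaHCO3, CH2Cl2, 0 °C → rt
Reagents that add atoms: none
Why: Dess–Martin oxidation of the neopentyl primary alcohol stops at the aldehyde, and since the α-carbon is quaternary neither epimerisation nor β-elimination of the aryloxy group is possible (the descriptor changes only through CIP priorities).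

Step 13
Reactants: 16 (3S)-7-(benzyloxy)-3-[2-(benzyloxy)-5-bromo-4-methoxyphenyl]chroman-3-carbaldehyde
Product: 17 (3R)-7-(benzyloxy)-3-[2-(benzyloxy)-5-bromo-4-methoxyphenyl]chroman
Conditions: RhCl(PPh3)3 (1.1 equiv), degassed xylene, 130 °C
Reagents that add atoms: none
Why: Tsuji–Wilkinson decarbonylation, in which oxidative addition of the formyl C–H bond, migration of the tertiary alkyl group from CO to rhodium and C–H reductive elimination all occur on the same face, so H should replace CHO with retention and leave the (R)-configured tertiary C3.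

Step 14
Reactants: 17 (3R)-7-(benzyloxy)-3-[2-(benzyloxy)-5-bromo-4-methoxyphenyl]chroman; 6 4-(benzyloxy)-2-hydroxybenzaldehyde
Product: 20 [4-(benzyloxy)-2-hydroxyphenyl]{4-(benzyloxy)-5-[(3R)-7-(benzyloxy)chroman-3-yl]-2-methoxyphenyl}methanol (both carbinol epimers), via aryllithium 18 (not isolated), via sodium phenolate 19 (not isolated)
Conditions: n-BuLi (1.05 equiv), THF, −78 °C; then 19 (from 6, NaH, THF, 0 °C), −78 → 0 °C; aq NH4Cl
Reagents that add atoms: none
Why: Bromine–lithium exchange followed by 1,2-addition of the aryllithium to the aldehyde, whose phenol is masked beforehand as the sodium phenolate so that it cannot protonate the organolithium; the new carbinol centre is uncontrolled and is erased in step 19.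

Step 15
Reactants: 21 2,6-dimethoxyphenol
Product: 22 2-(benzyloxy)-1,3-dimethoxybenzene
Conditions: BnBr, K2CO3, DMF, 60 °C
Reagents that add atoms: benzyl bromide, BrCc1ccccc1
Why: Williamson etherification of the hindered phenoxide, with mild heating to offset the two ortho methoxy groups.

Step 16
Reactants: 22 2-(benzyloxy)-1,3-dimethoxybenzene
Product: 23 2-(benzyloxy)-4-bromo-1,3-dimethoxybenzene
Conditions: NBS (1.0 equiv), MeCN, 0 °C → rt
Reagents that add atoms: N-bromosuccinimide, O=C1CCC(=O)N1Br
Why: Electrophilic aromatic bromination para to one methoxy group and ortho to the other (C4) is favoured over the position para to the twisted central benzyloxy group, and one equivalent of NBS limits dibromination.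

Step 17
Reactants: 23 2-(benzyloxy)-4-bromo-1,3-dimethoxybenzene; 24 ethylene oxide
Product: 26 2-[3-(benzyloxy)-2,4-dimethoxyphenyl]ethanol, via aryllithium 25 (not isolated)
Conditions: n-BuLi, THF, −78 °C; ethylene oxide (3 equiv), −78 °C → rt; aq NH4Cl
Reagents that add atoms: none
Why: Bromine–lithium exchange at −78 °C (faster than deprotonation of the benzyl ether) and SN2 opening of the epoxide by the aryllithium add the two-carbon chain in one operation.

Step 18
Reactants: 26 2-[3-(benzyloxy)-2,4-dimethoxyphenyl]ethanol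
Product: 27 2-[3-(benzyloxy)-2,4-dimethoxyphenyl]acetaldehyde
Conditions: Dess–Martin periodinane, NaHCO3, CH2Cl2, 0 °C; used at once
Reagents that add atoms: none
Why: Dess–Martin oxidation stops at the aldehyde under buffered, non-enolising conditions, which suits a sensitive arylacetaldehyde.

Step 19
Reactants: 20 [4-(benzyloxy)-2-hydroxyphenyl]{4-(benzyloxy)-5-[(3R)-7-(benzyloxy)chroman-3-yl]-2-methoxyphenyl}methanol; 27 2-[3-(benzyloxy)-2,4-dimethoxyphenyl]acetaldehyde
Product: 30 (3R,4S)-7-(benzyloxy)-4-{4-(benzyloxy)-5-[(3R)-7-(benzyloxy)chroman-3-yl]-2-methoxyphenyl}-3-[3-(benzyloxy)-2,4-dimethoxyphenyl]chroman-2-ol (anomer mixture), via quinone methide 28 (not isolated), via enamine 29 (not isolated)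
Conditions: (R)-α,α-diphenylprolinol TMS ether (20 mol%), PhCO2H (20 mol%), CHCl3, rt
Reagents that add atoms: none
Why: Aminocatalytic formal [4+2] annulation, in which the acid co-catalyst dehydrates the carbinol to the ortho-quinone methide 28, the E-enamine 29 adds to its exocyclic carbon (Michael addition) from the face left open by the diphenyl(silyloxy)methyl group, and phenoxide closure on the iminium followed by hydrolysis gives the lactol; by analogy with syn-selective enamine Michael additions the (R)-catalyst should set C3 as R and C4 as S (3,4-trans), and the enolisable C3 can equilibrate to the more stable trans isomer.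

Step 20
Reactants: 30 (3R,4S)-7-(benzyloxy)-4-{4-(benzyloxy)-5-[(3R)-7-(benzyloxy)chroman-3-yl]-2-methoxyphenyl}-3-[3-(benzyloxy)-2,4-dimethoxyphenyl]chroman-2-ol
Product: 31 (3R,4S)-7-(benzyloxy)-4-{4-(benzyloxy)-5-[(3R)-7-(benzyloxy)chroman-3-yl]-2-methoxyphenyl}-3-[3-(benzyloxy)-2,4-dimethoxyphenyl]chroman
Conditions: Et3SiH, BF3·OEt2, CH2Cl2, −78 → −20 °C
Reagents that add atoms: none
Why: Ionic hydrogenation of the lactol, in which BF3 ionises the anomeric hydroxyl to the cyclic oxocarbenium ion and triethylsilane reduces it to the chroman CH2 without touching C3 or C4.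

Step 21
Reactants: 31 (3R,4S)-7-(benzyloxy)-4-{4-(benzyloxy)-5-[(3R)-7-(benzyloxy)chroman-3-yl]-2-methoxyphenyl}-3-[3-(benzyloxy)-2,4-dimethoxyphenyl]chroman
Product: 32 (3R,4S)-4-{4-hydroxy-5-[(3R)-7-hydroxychroman-3-yl]-2-methoxyphenyl}-3-(3-hydroxy-2,4-dimethoxyphenyl)chroman-7-ol
Conditions: H2 (1 atm), 10% Pd/C, EtOAc/MeOH, rt
Reagents that add atoms: none
Why: Hydrogenolysis of the four benzyl aryl ethers over palladium should be clean because the chroman C–O bonds are not benzylic and the diarylmethine C–C bonds are inert.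

**Compound list**

1 | 2-bromo-5-methoxyphenol | COc1ccc(Br)c(O)c1 | starting material
2 | 2-(benzyloxy)-1-bromo-4-methoxybenzene | COc1ccc(Br)c(OCc2ccccc2)c1 | intermediate
3 | diethyl malonate | CCOC(=O)CC(=O)OCC | starting material
4 | diethyl 2-[2-(benzyloxy)-4-methoxyphenyl]malonate | CCOC(=O)C(C(=O)OCC)c1ccc(OC)cc1OCc1ccccc1 | intermediate
5 | diethyl 2-[2-(benzyloxy)-5-bromo-4-methoxyphenyl]malonate | CCOC(=O)C(C(=O)OCC)c1cc(Br)c(OC)cc1OCc1ccccc1 | intermediate
6 | 4-(benzyloxy)-2-hydroxybenzaldehyde | O=Cc1ccc(OCc2ccccc2)cc1O | starting material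
7 | 2-(allyloxy)-4-(benzyloxy)benzaldehyde | C=CCOc1cc(OCc2ccccc2)ccc1C=O | intermediate
8 | [2-(allyloxy)-4-(benzyloxy)phenyl]methanol | C=CCOc1cc(OCc2ccccc2)ccc1CO | intermediate
9 | 2-(allyloxy)-4-(benzyloxy)-1-(bromomethyl)benzene | C=CCOc1cc(OCc2ccccc2)ccc1CBr | intermediate
10 | diethyl 2-[2-(allyloxy)-4-(benzyloxy)benzyl]-2-[2-(benzyloxy)-5-bromo-4-methoxyphenyl]malonate | CCOC(=O)C(Cc1ccc(OCc2ccccc2)cc1OCC=C)(C(=O)OCC)c1cc(Br)c(OC)cc1OCc1ccccc1 | intermediate
11 | 2-[2-(allyloxy)-4-(benzyloxy)benzyl]-2-[2-(benzyloxy)-5-bromo-4-methoxyphenyl]propane-1,3-diol | OCC(CO)(Cc1ccc(OCc2ccccc2)cc1OCC=C)c1cc(Br)c(OC)cc1OCc1ccccc1 | intermediate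
12 | 2-[2-(allyloxy)-4-(benzyloxy)benzyl]-2-[2-(benzyloxy)-5-bromo-4-methoxyphenyl]-3-hydroxypropyl 4-methylbenzenesulfonate (racemic; not isolated) | Cc1ccc(cc1)S(=O)(=O)OCC(CO)(Cc1ccc(OCc2ccccc2)cc1OCC=C)c1cc(Br)c(OC)cc1OCc1ccccc1 | intermediate
13 | 3-[2-(allyloxy)-4-(benzyloxy)benzyl]-3-[2-(benzyloxy)-5-bromo-4-methoxyphenyl]oxetane | C=CCOc1cc(OCc2ccccc2)ccc1CC1(COC1)c1cc(Br)c(OC)cc1OCc1ccccc1 | intermediate
14 | 5-(benzyloxy)-2-({3-[2-(benzyloxy)-5-bromo-4-methoxyphenyl]oxetan-3-yl}methyl)phenol | COc1cc(OCc4ccccc4)c(C2(Cc3ccc(OCc4ccccc4)cc3O)COC2)cc1Br | intermediate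
15 | [(3R)-7-(benzyloxy)-3-[2-(benzyloxy)-5-bromo-4-methoxyphenyl]chroman-3-yl]methanol | COc1cc(OCc4ccccc4)c([C@]2(CO)COc3cc(OCc4ccccc4)ccc3C2)cc1Br | intermediate
16 | (3S)-7-(benzyloxy)-3-[2-(benzyloxy)-5-bromo-4-methoxyphenyl]chroman-3-carbaldehyde | COc1cc(OCc4ccccc4)c([C@]2(C=O)COc3cc(OCc4ccccc4)ccc3C2)cc1Br | intermediate
17 | (3R)-7-(benzyloxy)-3-[2-(benzyloxy)-5-bromo-4-methoxyphenyl]chroman | COc1cc(OCc4ccccc4)c([C@@H]2COc3cc(OCc4ccccc4)ccc3C2)cc1Br | intermediate
18 | {4-(benzyloxy)-5-[(3R)-7-(benzyloxy)chroman-3-yl]-2-methoxyphenyl}lithium (not isolated) | COc1cc(OCc4ccccc4)c([C@@H]2COc3cc(OCc4ccccc4)ccc3C2)cc1[Li] | intermediate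
19 | sodium 5-(benzyloxy)-2-formylphenolate (not isolated) | [Na+].[O-]c1cc(OCc2ccccc2)ccc1C=O | intermediate
20 | [4-(benzyloxy)-2-hydroxyphenyl]{4-(benzyloxy)-5-[(3R)-7-(benzyloxy)chroman-3-yl]-2-methoxyphenyl}methanol (both carbinol epimers) | COc1cc(OCc4ccccc4)c([C@@H]2COc3cc(OCc4ccccc4)ccc3C2)cc1C(O)c1ccc(OCc2ccccc2)cc1O | intermediate
21 | 2,6-dimethoxyphenol | COc1cccc(OC)c1O | starting material
22 | 2-(benzyloxy)-1,3-dimethoxybenzene | COc1cccc(OC)c1OCc1ccccc1 | intermediate
23 | 2-(benzyloxy)-4-bromo-1,3-dimethoxybenzene | COc1ccc(Br)c(OC)c1OCc1ccccc1 | intermediate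
24 | ethylene oxide | C1CO1 | starting material
25 | [3-(benzyloxy)-2,4-dimethoxyphenyl]lithium (not isolated) | COc1ccc([Li])c(OC)c1OCc1ccccc1 | intermediate
26 | 2-[3-(benzyloxy)-2,4-dimethoxyphenyl]ethanol | COc1ccc(CCO)c(OC)c1OCc1ccccc1 | intermediate
27 | 2-[3-(benzyloxy)-2,4-dimethoxyphenyl]acetaldehyde | COc1ccc(CC=O)c(OC)c1OCc1ccccc1 | intermediate
28 | 3-(benzyloxy)-6-({4-(benzyloxy)-5-[(3R)-7-(benzyloxy)chroman-3-yl]-2-methoxyphenyl}methylidene)cyclohexa-2,4-dien-1-one (ortho-quinone methide, alkene geometry open; not isolated) | COc1cc(OCc4ccccc4)c([C@@H]2COc3cc(OCc4ccccc4)ccc3C2)cc1C=C1C=CC(OCc2ccccc2)=CC1=O | intermediate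
29 | (R)-1-{(E)-2-[3-(benzyloxy)-2,4-dimethoxyphenyl]ethenyl}-2-[diphenyl(trimethylsilyloxy)methyl]pyrrolidine (not isolated) | C[Si](C)(C)OC(c1ccccc1)(c1ccccc1)[C@H]1CCCN1/C=C/c1ccc(OC)c(OCc2ccccc2)c1OC | intermediate
30 | (3R,4S)-7-(benzyloxy)-4-{4-(benzyloxy)-5-[(3R)-7-(benzyloxy)chroman-3-yl]-2-methoxyphenyl}-3-[3-(benzyloxy)-2,4-dimethoxyphenyl]chroman-2-ol (anomer mixture) | COc1cc(OCc4ccccc4)c([C@@H]2COc3cc(OCc4ccccc4)ccc3C2)cc1[C@@H]1c2ccc(OCc3ccccc3)cc2OC(O)[C@H]1c1ccc(OC)c(OCc2ccccc2)c1OC | intermediate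
31 | (3R,4S)-7-(benzyloxy)-4-{4-(benzyloxy)-5-[(3R)-7-(benzyloxy)chroman-3-yl]-2-methoxyphenyl}-3-[3-(benzyloxy)-2,4-dimethoxyphenyl]chroman | COc1cc(OCc4ccccc4)c([C@@H]2COc3cc(OCc4ccccc4)ccc3C2)cc1[C@@H]1c2ccc(OCc3ccccc3)cc2OC[C@H]1c1ccc(OC)c(OCc2ccccc2)c1OC | intermediate
32 | (3R,4S)-4-{4-hydroxy-5-[(3R)-7-hydroxychroman-3-yl]-2-methoxyphenyl}-3-(3-hydroxy-2,4-dimethoxyphenyl)chroman-7-ol | COc1cc(O)c([C@@H]2COc3cc(O)ccc3C2)cc1[C@@H]1c2ccc(O)cc2OC[C@H]1c1ccc(OC)c(O)c1OC | target

**Count**

Total steps: 21. Longest linear sequence: 14 (steps 1–3, 7–14, 19–21).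

**Steps most likely to fail**

Step 19. The enamine may discriminate the two faces of the hindered, very electron-rich diaryl quinone methide poorly; that would give the C4-epimeric series, which equilibration at C3 cannot repair. The quinone methide may also oligomerise before it is intercepted. The fallback moves stereocontrol from the nucleophile to the electrophile. It sets out from compounds 27 and 20. Aldehyde 27 is converted with TBSOTf and Et3N in CH2Cl2 into tert-butyl({2-[3-(benzyloxy)-2,4-dimethoxyphenyl]ethenyl}oxy)dimethylsilane F1 (E/Z mixture). Carbinol 20 and F1 are then combined under a chiral BINOL-derived phosphoric acid such as TRIP, which dehydrates 20 to quinone methide 28 and stays hydrogen-bonded to its carbonyl oxygen. Mukaiyama–Michael addition and ring closure should give the 2-(tert-butyldimethylsilyloxy)chroman F2. Et3SiH/BF3·OEt2 reduces this silyl acetal directly, and the fallback comes back to the route at compound 31.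

Step 13. β-Hydride elimination from the tertiary alkyl–rhodium hydride (towards the isoflav-3-ene) and oxidative addition of rhodium into the C–Br bond at 130 °C may compete with C–H reductive elimination. The fallback removes the halide before the metal step and sets out from compound 15. Treatment with n-BuLi (2.2 equiv, THF, −78 °C) and excess TMSCl should give the C,O-bis(trimethylsilyl) compound F3. K2CO3/MeOH work-up cleaves its O–Si bond to the arylsilane alcohol F4. Dess–Martin oxidation gives the arylsilane aldehyde F5. Decarbonylation, now halide-free and so open to higher temperature or to catalytic Rh/dppp conditions, gives the 5'-trimethylsilyl isoflavan F6. Ipso-bromodesilylation with NBS in MeCN, directed by the β-silicon effect, returns to the route at compound 17. This answers the C–Br insertion only; β-hydride elimination is intrinsic to the metal step.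

Step 11. The catalyst may differentiate the two enantiotopic CH2 groups insufficiently, or a racemic background opening (uncatalysed, or assisted by the electron-rich C3 aryl ring) may erode the enantiomeric purity. The fallback forms the same O1–C2 bond but desymmetrises the diol instead of the oxetane, and sets out from compound 11. Catalytic enantioselective monobenzoylation of the prochiral diol (chiral Cu(II)–bis(oxazoline) complex, BzCl, Et3N) should give the (2S)-monobenzoate F7. Pd(PPh3)4/morpholine removes the allyl group to give the phenol monobenzoate F8. Mitsunobu cyclisation (PPh3, DIAD, PhMe, 60 °C) closes the chroman on the unacylated arm in a 6-exo-tet mode to give the chromanylmethyl benzoate F9. Methanolysis (K2CO3, MeOH) returns to the route at compound 15.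

**Further compounds**

F1 | step 19 | tert-butyl({2-[3-(benzyloxy)-2,4-dimethoxyphenyl]ethenyl}oxy)dimethylsilane (E/Z mixture) | COc1ccc(C=CO[Si](C)(C)C(C)(C)C)c(OC)c1OCc1ccccc1
F2 | step 19 | tert-butyl{[(3R,4S)-7-(benzyloxy)-4-{4-(benzyloxy)-5-[(3R)-7-(benzyloxy)chroman-3-yl]-2-methoxyphenyl}-3-[3-(benzyloxy)-2,4-dimethoxyphenyl]chroman-2-yl]oxy}dimethylsilane | COc1cc(OCc4ccccc4)c([C@@H]2COc3cc(OCc4ccccc4)ccc3C2)cc1[C@@H]1c2ccc(OCc3ccccc3)cc2OC(O[Si](C)(C)C(C)(C)C)[C@H]1c1ccc(OC)c(OCc2ccccc2)c1OC
F3 | step 13 | {[(3S)-7-(benzyloxy)-3-[2-(benzyloxy)-4-methoxy-5-(trimethylsilyl)phenyl]chroman-3-yl]methoxy}trimethylsilane | COc1cc(OCc4ccccc4)c([C@]2(CO[Si](C)(C)C)COc3cc(OCc4ccccc4)ccc3C2)cc1[Si](C)(C)C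
F4 | step 13 | [(3R)-7-(benzyloxy)-3-[2-(benzyloxy)-4-methoxy-5-(trimethylsilyl)phenyl]chroman-3-yl]methanol | COc1cc(OCc4ccccc4)c([C@]2(CO)COc3cc(OCc4ccccc4)ccc3C2)cc1[Si](C)(C)C
F5 | step 13 | (3S)-7-(benzyloxy)-3-[2-(benzyloxy)-4-methoxy-5-(trimethylsilyl)phenyl]chroman-3-carbaldehyde | COc1cc(OCc4ccccc4)c([C@]2(C=O)COc3cc(OCc4ccccc4)ccc3C2)cc1[Si](C)(C)C
F6 | step 13 | {4-(benzyloxy)-5-[(3R)-7-(benzyloxy)chroman-3-yl]-2-methoxyphenyl}trimethylsilane | COc1cc(OCc4ccccc4)c([C@@H]2COc3cc(OCc4ccccc4)ccc3C2)cc1[Si](C)(C)C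
F7 | step 11 | (2S)-2-[2-(allyloxy)-4-(benzyloxy)benzyl]-2-[2-(benzyloxy)-5-bromo-4-methoxyphenyl]-3-hydroxypropyl benzoate | COc1cc(OCc4ccccc4)c([C@](Cc3ccc(OCc4ccccc4)cc3OCC=C)(COC(=O)c5ccccc5)CO)cc1Br
F8 | step 11 | (2S)-2-[4-(benzyloxy)-2-hydroxybenzyl]-2-[2-(benzyloxy)-5-bromo-4-methoxyphenyl]-3-hydroxypropyl benzoate | COc1cc(OCc4ccccc4)c([C@](Cc3ccc(OCc4ccccc4)cc3O)(COC(=O)c5ccccc5)CO)cc1Br
F9 | step 11 | [(3S)-7-(benzyloxy)-3-[2-(benzyloxy)-5-bromo-4-methoxyphenyl]chroman-3-yl]methyl benzoate | COc1cc(OCc4ccccc4)c([C@]2(COC(=O)c5ccccc5)COc3cc(OCc4ccccc4)ccc3C2)cc1Br
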